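The target is divided at the ester between the primary alcohol on B4 and the left acid, and each half is made from one enantiomer of 4-isopropylcyclohexenone. Everything rests on ring C, the seven-membered lactone: its ring oxygen, the adjacent CH2 and the carboxyl-bearing alkene carbon are an acrylate unit set between the carboxyl carbon on B3 and the alkene CH on B2 of cyclohexane ring B. One operation joins a cis formyl acid (CHO on B2, CO2H on B3, B4 diol as acetonide) with a 2-phosphonoacrylate, making the O–CH2 bond and the ring alkene and closing ring C. The formyl acid arises regiodefined from an enone–allene photoadduct.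

Key step: step 11

Labels: ring B is the cyclohexane of the right half (B1 isopropyl carbon, B2, B3, B4 carbinol carbon, B5, B6). C7 and C8 are the two carbons added in the photocycloaddition, bonded to B2 and B3. Ring A is the cyclohexene of the left half; its carbons are named by what they carry: the isopropyl carbon, the side-chain carbon next to it, the alkene CH and the alkene carbon that bears CH2OH.

Remark: the isopropyl carbon of ring B (B1) is S and that of ring A is R, so the two halves need enantiomeric 4-isopropylcyclohexenones, made with enantiomeric catalysts.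

Remark: allene is the two-carbon partner because its methylene carbon ends on C8, so the later cleavage gives acid on B3 and aldehyde on B2 without having to tell two like aldehydes apart.

Assumption: the prolinol ether catalyst shields the enamine in its usual sense, so the (S)-catalyst gives the (S)-oxohexanal and the (R)-catalyst its enantiomer; if the sense were opposite, the two catalysts are exchanged.

Step 1
Reactants: 1 3-methylbutanal; 2 but-3-en-2-one
Product: 3 (S)-2-isopropyl-5-oxohexanal
Conditions: (S)-2-[methoxy(diphenyl)methyl]pyrrolidine (5 mol %), ethyl 3,4-dihydroxybenzoate (20 mol %), neat, 4 °C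
Reagents that add atoms: none
Why: Enamine-catalysed asymmetric Michael addition; the diphenyl(methoxy)methyl arm covers one face of the E-enamine, so the enone is taken up on the open face and the isopropyl-bearing centre (later B1) should be set as S.

Step 2
Reactants: 3 (S)-2-isopropyl-5-oxohexanal
Product: 4 (S)-4-isopropylcyclohex-2-en-1-one
Conditions: LiOH, i-PrOH, rt
Reagents that add atoms: none
Why: Intramolecular aldol condensation of the methyl ketone onto the aldehyde closes the six-membered enone, and the mild base should limit enolisation of the aldehyde α-centre before ring closure.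

Step 3
Reactants: 4 (S)-4-isopropylcyclohex-2-en-1-one; 5 propa-1,2-diene
Product: 6 (1R,5S,6S)-5-isopropyl-8-methylenebicyclo[4.2.0]octan-2-one
Conditions: hν (Hg lamp, Pyrex), THF, −78 °C; then basic Al2O3
Reagents that add atoms: none
Why: Enone–allene [2+2] photocycloaddition; the excited enone bonds at its β-carbon (B2) on the face away from the neighbouring isopropyl group and the central allene carbon ends on the α-carbon (B3) in the usual head-to-head sense, which sets B2 and B3, and alumina should turn any trans-fused adduct into the cis-fused ketone.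

Step 4
Reactants: 6 (1R,5S,6S)-5-isopropyl-8-methylenebicyclo[4.2.0]octan-2-one
Product: 7 (1R,2R,5S,6S)-2-{[isopropoxy(dimethyl)silyl]methyl}-5-isopropyl-8-methylenebicyclo[4.2.0]octan-2-ol
Conditions: (i-PrO)Me2SiCH2MgCl, CeCl3, THF, −78 → 0 °C; aq. NH4Cl
Reagents that add atoms: (isopropoxydimethylsilyl)methylmagnesium chloride, CC(C)O[Si](C)(C)C[Mg]Cl
Why: 1,2-Addition of a hydroxymethyl anion equivalent (cerium-modified Grignard addition, little enolisation); the reagent should enter axially on the ketone face opposite the axial cyclobutane bond on B3, which sets B4 with its oxygen cis to C8.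

Step 5
Reactants: 7 the silylmethyl carbinol
Product: 8 (1R,2R,5S,6S)-2-(hydroxymethyl)-5-isopropyl-8-methylenebicyclo[4.2.0]octan-2-ol
Conditions: H2O2 (30 % aq.), KF, KHCO3, THF/MeOH, rt
Reagents that add atoms: hydrogen peroxide, OO
Why: Tamao–Fleming oxidation converts the C–Si bond of the alkoxysilane into C–OH under conditions that should leave the methylene group and the tertiary alcohol untouched.

Step 6
Reactants: 8 the 1,2-diol
Product: 9 acetonide of 8 (spiro-dioxolane on B4)
Conditions: Me2C(OMe)2, PPTS (cat.), CH2Cl2, rt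
Reagents that add atoms: 2,2-dimethoxypropane, COC(C)(C)OC
Why: Acid-catalysed transketalisation masks both hydroxyls, which avoids a free β-hydroxy ketone (retro-aldol) once C8 becomes a carbonyl.

Step 7
Reactants: 9 acetonide of 8
Product: 11 cyclobutanone (ketone on C8), via ozonide 10 (not isolated)
Conditions: O3, CH2Cl2, −78 °C; then PPh3, −78 °C → rt
Reagents that add atoms: ozone, [O-][O+]=O
Why: Ozonolysis of the 1,1-disubstituted alkene with reductive work-up should give the cyclobutanone on C8, the carbon bonded to B3.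

Step 8
Reactants: 11 cyclobutanone
Product: 12 trimethylsilyl enol ether of 11 (C7=C8, OSiMe3 on C8)
Conditions: LiN(i-Pr)2, Me3SiCl, THF, −78 °C
Reagents that add atoms: chlorotrimethylsilane, C[Si](C)(C)Cl
Why: Kinetic enolate formation and O-silylation; the base should take the open C7 methylene and not the hindered ring-fusion CH on B3, whose enolate would be a strained ring-fusion cyclobutene.

Step 9
Reactants: 12 trimethylsilyl enol ether
Product: 14 (5R,6S,7S,8S)-7-formyl-8-isopropyl-2,2-dimethyl-1,3-dioxaspiro[4.5]decane-6-carboxylic acid, via silyl ester 13 (not isolated)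
Conditions: O3, CH2Cl2, −78 °C; then Me2S, → rt; then H2O
Reagents that add atoms: ozone, [O-][O+]=O
Why: Ozonolysis of a silyl enol ether cleaves C7=C8 so that the silyloxy carbon C8 (on B3) should emerge as a silyl carboxylate, hydrolysed on work-up, and C7 (on B2) as the aldehyde; the product is expected to rest as its cyclic hydroxylactone tautomer.

Step 10
Reactants: 15 tert-butyl 2-(diethoxyphosphoryl)acetate
Product: 18 tert-butyl 2-(diethoxyphosphoryl)acrylate, via Mannich base 16 (not isolated), via methiodide 17 (not isolated)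
Conditions: NaH, THF, 0 °C; CH2=NMe2+ I−, 0 °C → rt; then MeI, rt; then aq. NaHCO3
Reagents that add atoms: N,N-dimethylmethyleneiminium iodide, C=[N+](C)C.[I-]
Why: Mannich reaction of the phosphonoacetate anion, quaternisation and E1cB loss of trimethylamine install the methylene group without acid or heat, so the tert-butyl ester should survive.

Step 11
Reactants: 14 the cis formyl acid; 18 tert-butyl 2-(diethoxyphosphoryl)acrylate
Product: 20 tert-butyl (5aR,6S,9R,9aS)-6-isopropyl-2',2'-dimethyl-1-oxo-1,5a,6,7,8,9a-hexahydro-3H-spiro[2-benzoxepine-9,4'-[1,3]dioxolane]-4-carboxylate, via Michael adduct 19 (not isolated)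
Conditions: Cs2CO3, MeCN (high dilution), 4 Å molecular sieves, 0 °C → rt
Reagents that add atoms: none
Why: Proposed new method: Cs2CO3 opens the hydroxylactone form of 14 to the carboxylate aldehyde, the carboxylate adds reversibly (oxa-Michael) to the doubly activated alkene of 18, and the phosphonate carbanion 19 then attacks the formyl group on B2 and expels diethyl phosphate (Horner–Wadsworth–Emmons), forming the O–CH2 bond and the ring alkene. The nearest precedent in kind is the base-mediated reaction of salicylaldehydes with 2-phosphonoacrylates, in which phenoxide conjugate addition is followed by ring-closing Horner–Wadsworth–Emmons olefination to give 2H-chromene-3-carboxylates; here the donor is a carboxylate instead of a phenoxide. Ring C closes by 7-exo-trig attack of the carbanion on the formyl carbon, and the alkene geometry is dictated by the ring, which tolerates only B2 cis to the OCH2 carbon. No stereocentre is created; B2 already has its more stable configuration trans to the isopropyl group and carbonate should not enolise B3. The step needs cyclisation to win over intermolecular olefination and over the poor Michael equilibrium of a weak donor; the cis-1,2 placement of carboxylate and aldehyde on ring B and high dilution favour ring closure, and since phosphate loss cannot revert, each adduct that cyclises is removed and the small equilibrium share of adduct is replenished.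

Step 12
Reactants: 1 3-methylbutanal; 2 but-3-en-2-one
Product: 21 (R)-2-isopropyl-5-oxohexanal
Conditions: (R)-2-[methoxy(diphenyl)methyl]pyrrolidine (5 mol %), ethyl 3,4-dihydroxybenzoate (20 mol %), neat, 4 °C
Reagents that add atoms: none
Why: The same enamine-catalysed Michael addition with the mirror-image catalyst should set the isopropyl-bearing centre (later the isopropyl carbon of ring A) as R.

Step 13
Reactants: 21 (R)-2-isopropyl-5-oxohexanal
Product: 22 (R)-4-isopropylcyclohex-2-en-1-one
Conditions: LiOH, i-PrOH, rt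
Reagents that add atoms: none
Why: Intramolecular aldol condensation, as in step 2.

Step 14
Reactants: 22 (R)-4-isopropylcyclohex-2-en-1-one
Product: 24 (3R,4R)-4-isopropyl-3-vinylcyclohex-1-en-1-yl trifluoromethanesulfonate, via magnesium enolate 23 (not isolated)
Conditions: CH2=CHMgBr, CuBr·SMe2 (10 mol %), THF, −78 → −40 °C; then PhNTf2, −78 °C → rt
Reagents that add atoms: vinylmagnesium bromide, C=C[Mg]Br; N-phenylbis(trifluoromethanesulfonimide), O=S(=O)(N(c1ccccc1)S(=O)(=O)C(F)(F)F)C(F)(F)F
Why: Copper-catalysed conjugate addition delivers the vinyl group anti to the adjacent isopropyl group (sets the side-chain carbon of ring A trans to the isopropyl carbon), and O-triflation of the regiodefined enolate fixes the ring alkene between the carbon next to the side-chain carbon and the triflate-bearing carbon.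

Step 15
Reactants: 24 the vinyl triflate
Product: 26 (3R,4R)-3-formyl-4-isopropylcyclohex-1-en-1-yl trifluoromethanesulfonate, via diol 25 (not isolated)
Conditions: OsO4 (2 mol %), NaIO4, 2,6-lutidine, dioxane/H2O, rt
Reagents that add atoms: osmium tetroxide, O=[Os](=O)(=O)=O; sodium periodate, [Na+].[O-][I](=O)(=O)=O
Why: Lemieux–Johnson oxidation; electrophilic OsO4 should dihydroxylate the monosubstituted vinyl group in preference to the triflate-deactivated ring alkene, and periodate cleaves the diol.

Step 16
Reactants: 26 the aldehyde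
Product: 27 methyl (Z)-2-bromo-3-[(1R,6R)-6-isopropyl-3-(trifluoromethanesulfonyloxy)cyclohex-2-en-1-yl]prop-2-enoate
Conditions: Ph3P=CHCO2Me, NBS, CH2Cl2, −20 °C; then 26, −20 → 40 °C
Reagents that add atoms: methyl (triphenylphosphoranylidene)acetate, COC(=O)C=P(c1ccccc1)(c1ccccc1)c1ccccc1; N-bromosuccinimide, O=C1CCC(=O)N1Br
Why: Wittig reaction of the bromo-stabilised ylide made in the flask should place the ring carbon trans to the ester ((Z)-bromoenoate) under neutral conditions that spare the α-centre, while the enol triflate keeps the ring alkene from moving into conjugation with the aldehyde.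

Step 17
Reactants: 27 the bromoenoate triflate
Product: 28 methyl (E)-2-(hydroxymethyl)-3-[(1R,6R)-3-(hydroxymethyl)-6-isopropylcyclohex-2-en-1-yl]prop-2-enoate
Conditions: Bu3SnCH2OH, Pd(PPh3)4 (10 mol %), LiCl, dioxane, 95 °C
Reagents that add atoms: (tributylstannyl)methanol, CCCC[Sn](CCCC)(CCCC)CO
Why: Stille coupling should transfer the hydroxymethyl group from tin to both sp2 electrophiles (enol triflate and vinyl bromide) with retention of alkene geometry.

Step 18
Reactants: 28 the diol ester
Product: 29 bis(tert-butyldimethylsilyl) ether of 28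
Conditions: TBSCl, imidazole, DMF, rt
Reagents that add atoms: tert-butylchlorodimethylsilane, CC(C)(C)[Si](C)(C)Cl
Why: Silylation of both primary allylic alcohols gives ethers that survive saponification and esterification and fall to acid at the end.

Step 19
Reactants: 29 the bis-silyl ether ester
Product: 30 (2E)-2-{[(tert-butyldimethylsilyl)oxy]methyl}-3-[(1R,6R)-3-{[(tert-butyldimethylsilyl)oxy]methyl}-6-isopropylcyclohex-2-en-1-yl]prop-2-enoic acid
Conditions: LiOH, THF/MeOH/H2O, 40 °C; then aq. HCl to pH 4, 0 °C
Reagents that add atoms: lithium hydroxide, [Li+].[OH-]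
Why: Saponification of the methyl ester; hydroxide is too weak to deprotonate the doubly allylic γ-position on ring A, and the silyl ethers should survive.

Step 20
Reactants: 20 the right-half lactone
Product: 31 tert-butyl (5aR,6S,9R,9aS)-9-hydroxy-9-(hydroxymethyl)-6-isopropyl-1-oxo-1,3,5a,6,7,8,9,9a-octahydro-2-benzoxepine-4-carboxylate
Conditions: AcOH/H2O/THF (3:1:1), 40 °C
Reagents that add atoms: none
Why: Acid-catalysed acetal hydrolysis that the tert-butyl ester and the lactone should survive; acyl migration to the freed primary hydroxyl is disfavoured because the lactone carbonyl on B3 and the CH2OH group on B4 are trans-diaxial.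

Step 21
Reactants: 30 the left acid; 31 the diol lactone
Product: 33 protected target (tert-butyl ester and bis-silyl ether), via mixed anhydride 32 (not isolated)
Conditions: 2,4,6-Cl3C6H2COCl, Et3N, toluene, rt; then 31, DMAP, rt
Reagents that add atoms: none
Why: Yamaguchi esterification should acylate the primary hydroxyl only, the tertiary hydroxyl on B4 being too hindered, and the already E-configured acid cannot lose geometry under DMAP.

Step 22
Reactants: 33 the protected target
Product: 34 CNP0361406.3
Conditions: CF3CO2H/CH2Cl2/H2O (10:10:1), 0 °C → rt; then pH 7 buffer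
Reagents that add atoms: none
Why: Acidolysis removes the tert-butyl ester (loss of 2-methylpropene) and both silyl ethers in one operation; the buffer work-up should hydrolyse any trifluoroacetate formed on the allylic alcohols.

Compound list
1 | 3-methylbutanal | CC(C)CC=O | starting material
2 | but-3-en-2-one | CC(=O)C=C | starting material
3 | (S)-2-isopropyl-5-oxohexanal | CC(=O)CC[C@@H](C(C)C)C=O | intermediate
4 | (S)-4-isopropylcyclohex-2-en-1-one | O=C1C=C[C@H](C(C)C)CC1 | intermediate
5 | propa-1,2-diene (allene) | C=C=C | starting material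
6 | (1R,5S,6S)-5-isopropyl-8-methylenebicyclo[4.2.0]octan-2-one (cis-fused, cyclobutane anti to isopropyl) | O=C1CC[C@@H](C(C)C)[C@@H]2CC(=C)[C@H]12 | intermediate
7 | (1R,2R,5S,6S)-2-{[isopropoxy(dimethyl)silyl]methyl}-5-isopropyl-8-methylenebicyclo[4.2.0]octan-2-ol | CC(C)O[Si](C)(C)C[C@@]1(O)CC[C@@H](C(C)C)[C@@H]2CC(=C)[C@H]12 | intermediate
8 | (1R,2R,5S,6S)-2-(hydroxymethyl)-5-isopropyl-8-methylenebicyclo[4.2.0]octan-2-ol | OC[C@@]1(O)CC[C@@H](C(C)C)[C@@H]2CC(=C)[C@H]12 | intermediate
9 | acetonide of 8: 5-isopropyl-2',2'-dimethyl-8-methylenespiro[bicyclo[4.2.0]octane-2,4'-[1,3]dioxolane], configuration as in 8 | CC1(C)OC[C@@]2(O1)CC[C@@H](C(C)C)[C@@H]3CC(=C)[C@H]23 | intermediate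
10 | ozonide of 9 (1,2,4-trioxolane spiro-fused at C8, spiro centre undefined) | CC1(C)OC[C@@]2(O1)CC[C@@H](C(C)C)[C@@H]3CC4(OCOO4)[C@H]23 | intermediate
11 | cyclobutanone: 5-isopropyl-2',2'-dimethylspiro[bicyclo[4.2.0]octane-2,4'-[1,3]dioxolan]-8-one, configuration as in 8 | CC1(C)OC[C@@]2(O1)CC[C@@H](C(C)C)[C@@H]3CC(=O)[C@H]23 | intermediate
12 | trimethylsilyl enol ether of 11 (C7=C8, OSiMe3 on C8) | CC1(C)OC[C@@]2(O1)CC[C@@H](C(C)C)[C@@H]3C=C(O[Si](C)(C)C)[C@H]23 | intermediate
13 | trimethylsilyl ester of 14 | CC1(C)OC[C@@]2(O1)CC[C@@H](C(C)C)[C@H](C=O)[C@@H]2C(=O)O[Si](C)(C)C | intermediate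
14 | (5R,6S,7S,8S)-7-formyl-8-isopropyl-2,2-dimethyl-1,3-dioxaspiro[4.5]decane-6-carboxylic acid (expected to rest as its hydroxylactone tautomer) | CC1(C)OC[C@@]2(O1)CC[C@@H](C(C)C)[C@H](C=O)[C@@H]2C(=O)O | intermediate
15 | tert-butyl 2-(diethoxyphosphoryl)acetate | CCOP(=O)(OCC)CC(=O)OC(C)(C)C | starting material
16 | tert-butyl 2-(diethoxyphosphoryl)-3-(dimethylamino)propanoate | CCOP(=O)(OCC)C(CN(C)C)C(=O)OC(C)(C)C | intermediate
17 | [3-tert-butoxy-2-(diethoxyphosphoryl)-3-oxopropyl]trimethylammonium iodide | CCOP(=O)(OCC)C(C[N+](C)(C)C)C(=O)OC(C)(C)C.[I-] | intermediate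
18 | tert-butyl 2-(diethoxyphosphoryl)acrylate | C=C(C(=O)OC(C)(C)C)P(=O)(OCC)OCC | intermediate
19 | Michael adduct: 3-tert-butoxy-2-(diethoxyphosphoryl)-3-oxopropyl ester of 14 (present as its carbanion, phosphonate carbon undefined) | CC1(C)OC[C@@]2(O1)CC[C@@H](C(C)C)[C@H](C=O)[C@@H]2C(=O)OCC(C(=O)OC(C)(C)C)P(=O)(OCC)OCC | intermediate
20 | tert-butyl (5aR,6S,9R,9aS)-6-isopropyl-2',2'-dimethyl-1-oxo-1,5a,6,7,8,9a-hexahydro-3H-spiro[2-benzoxepine-9,4'-[1,3]dioxolane]-4-carboxylate (cis-fused lactone) | CC1(C)OC[C@@]2(O1)CC[C@@H](C(C)C)[C@@H]3C=C(C(=O)OC(C)(C)C)COC(=O)[C@@H]32 | intermediate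
21 | (R)-2-isopropyl-5-oxohexanal | CC(=O)CC[C@H](C(C)C)C=O | intermediate
22 | (R)-4-isopropylcyclohex-2-en-1-one | O=C1C=C[C@@H](C(C)C)CC1 | intermediate
23 | bromomagnesium enolate of (3R,4R)-4-isopropyl-3-vinylcyclohexanone (enolate alkene on the side of the vinyl-bearing carbon) | CC(C)[C@H]1CCC(O[Mg]Br)=C[C@@H]1C=C | intermediate
24 | (3R,4R)-4-isopropyl-3-vinylcyclohex-1-en-1-yl trifluoromethanesulfonate | CC(C)[C@H]1CCC(OS(=O)(=O)C(F)(F)F)=C[C@@H]1C=C | intermediate
25 | 1,2-diol from 24 (vinyl group dihydroxylated, carbinol centre undefined) | CC(C)[C@H]1CCC(OS(=O)(=O)C(F)(F)F)=C[C@@H]1C(O)CO | intermediate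
26 | (3R,4R)-3-formyl-4-isopropylcyclohex-1-en-1-yl trifluoromethanesulfonate | CC(C)[C@H]1CCC(OS(=O)(=O)C(F)(F)F)=C[C@@H]1C=O | intermediate
27 | methyl (Z)-2-bromo-3-[(1R,6R)-6-isopropyl-3-(trifluoromethanesulfonyloxy)cyclohex-2-en-1-yl]prop-2-enoate | CC(C)[C@H]1CCC(OS(=O)(=O)C(F)(F)F)=C[C@@H]1/C=C(\Br)C(=O)OC | intermediate
28 | methyl (E)-2-(hydroxymethyl)-3-[(1R,6R)-3-(hydroxymethyl)-6-isopropylcyclohex-2-en-1-yl]prop-2-enoate | CC(C)[C@H]1CCC(CO)=C[C@@H]1/C=C(\CO)C(=O)OC | intermediate
29 | bis(tert-butyldimethylsilyl) ether of 28 | CC(C)[C@H]1CCC(CO[Si](C)(C)C(C)(C)C)=C[C@@H]1/C=C(\CO[Si](C)(C)C(C)(C)C)C(=O)OC | intermediate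
30 | (2E)-2-{[(tert-butyldimethylsilyl)oxy]methyl}-3-[(1R,6R)-3-{[(tert-butyldimethylsilyl)oxy]methyl}-6-isopropylcyclohex-2-en-1-yl]prop-2-enoic acid | CC(C)[C@H]1CCC(CO[Si](C)(C)C(C)(C)C)=C[C@@H]1/C=C(\CO[Si](C)(C)C(C)(C)C)C(=O)O | intermediate
31 | tert-butyl (5aR,6S,9R,9aS)-9-hydroxy-9-(hydroxymethyl)-6-isopropyl-1-oxo-1,3,5a,6,7,8,9,9a-octahydro-2-benzoxepine-4-carboxylate | OC[C@@]1(O)CC[C@@H](C(C)C)[C@@H]2C=C(C(=O)OC(C)(C)C)COC(=O)[C@@H]21 | intermediate
32 | mixed anhydride of 30 with 2,4,6-trichlorobenzoic acid | CC(C)[C@H]1CCC(CO[Si](C)(C)C(C)(C)C)=C[C@@H]1/C=C(\CO[Si](C)(C)C(C)(C)C)C(=O)OC(=O)c1c(Cl)cc(Cl)cc1Cl | intermediate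
33 | protected target: ester of 30 with the primary hydroxyl of 31 (tert-butyl ester, two silyl ethers) | CC(C)[C@H]1CCC(CO[Si](C)(C)C(C)(C)C)=C[C@@H]1/C=C(\CO[Si](C)(C)C(C)(C)C)C(=O)OC[C@@]1(O)CC[C@@H](C(C)C)[C@@H]2C=C(C(=O)OC(C)(C)C)COC(=O)[C@@H]21 | intermediate
34 | CNP0361406.3: (5aR,6S,9R,9aS)-9-hydroxy-9-({[(2E)-2-(hydroxymethyl)-3-[(1R,6R)-3-(hydroxymethyl)-6-isopropylcyclohex-2-en-1-yl]prop-2-enoyl]oxy}methyl)-6-isopropyl-1-oxo-1,3,5a,6,7,8,9,9a-octahydro-2-benzoxepine-4-carboxylic acid | CC(C)[C@H]1CCC(CO)=C[C@@H]1/C=C(\CO)C(=O)OC[C@@]1(O)CC[C@@H](C(C)C)[C@@H]2C=C(C(=O)O)COC(=O)[C@@H]21 | target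

Total step count: 22. Longest linear sequence: 13 steps (steps 1–9, 11, 20–22).

Steps most likely to fail

Step 11 (key step). The weak carboxylate may add to 18 more slowly than 18 oligomerises, the lactol hydroxyl of the hydroxylactone form may add in its place, the Michael adduct may olefinate a second molecule instead of closing the ring, or prolonged base contact may epimerise B2. The fallback uses known chemistry only and sets out from 14. Wittig methylenation of the formyl group with excess Ph3P=CH2 in THF gives the vinyl acid, the 7-vinyl analogue of 14 F1. O-Alkylation of its cesium salt with tert-butyl 2-(bromomethyl)acrylate (Cs2CO3, DMF) gives the 2-(tert-butoxycarbonyl)allyl ester F2. Ring-closing metathesis with the second-generation Hoveyda–Grubbs catalyst in toluene at 80 °C joins the vinyl group to the acrylate methylene with loss of ethene and comes back to the route at 20.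

Step 17 (double hydroxymethyl Stille coupling). Transfer of the hydroxymethyl group from tin is slow, so butyl transfer, protodehalogenation of the bromoenoate or coupling at only one of the two sites may dominate. The fallback avoids carbon transfer from tin and sets out from 26. Sodium 4-methoxybenzyl oxide (from the alcohol and NaH in THF) adds to methyl 2-(dimethoxyphosphoryl)acrylate and the resulting phosphonate anion olefinates 26 to give the 4-methoxybenzyl ether triflate F3. Palladium-catalysed formylation of the enol triflate (Pd(PPh3)4, CO, Bu3SnH, THF) gives the ring enal F4. Luche reduction (NaBH4, CeCl3, MeOH) gives the ring allylic alcohol F5, and DDQ in buffered CH2Cl2 removes the 4-methoxybenzyl group and comes back to the route at 28.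

Step 9 (ozonolysis of the silyloxycyclobutene). The strained enol ether may react abnormally with ozone, with over-oxidation of the new aldehyde or oxygen insertion instead of clean cleavage. The fallback sets out from 12. Rubottom oxidation (mCPBA, NaHCO3, CH2Cl2, then dilute acid) gives the α-hydroxycyclobutanone F6, hydroxylated on C7. NaIO4 in aqueous THF then cleaves the C7–C8 bond of the α-ketol, leaving the acid on C8 and the aldehyde on C7, and comes back to the route at 14.

Further compounds
F1 | step 11 | 8-isopropyl-2,2-dimethyl-7-vinyl-1,3-dioxaspiro[4.5]decane-6-carboxylic acid, configuration as in 14 | CC1(C)OC[C@@]2(O1)CC[C@@H](C(C)C)[C@H](C=C)[C@@H]2C(=O)O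
F2 | step 11 | 2-(tert-butoxycarbonyl)prop-2-en-1-yl ester of F1 | CC1(C)OC[C@@]2(O1)CC[C@@H](C(C)C)[C@H](C=C)[C@@H]2C(=O)OCC(=C)C(=O)OC(C)(C)C
F3 | step 17 | methyl (E)-3-[6-isopropyl-3-(trifluoromethanesulfonyloxy)cyclohex-2-en-1-yl]-2-{[(4-methoxybenzyl)oxy]methyl}prop-2-enoate, ring configuration as in 26 | CC(C)[C@H]1CCC(OS(=O)(=O)C(F)(F)F)=C[C@@H]1/C=C(\COCc1ccc(OC)cc1)C(=O)OC
F4 | step 17 | methyl (E)-3-(3-formyl-6-isopropylcyclohex-2-en-1-yl)-2-{[(4-methoxybenzyl)oxy]methyl}prop-2-enoate, ring configuration as in 26 | CC(C)[C@H]1CCC(C=O)=C[C@@H]1/C=C(\COCc1ccc(OC)cc1)C(=O)OC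
F5 | step 17 | methyl (E)-3-[3-(hydroxymethyl)-6-isopropylcyclohex-2-en-1-yl]-2-{[(4-methoxybenzyl)oxy]methyl}prop-2-enoate, ring configuration as in 26 | CC(C)[C@H]1CCC(CO)=C[C@@H]1/C=C(\COCc1ccc(OC)cc1)C(=O)OC
F6 | step 9 | α-hydroxycyclobutanone: 7-hydroxy derivative of 11 (C7 configuration undefined) | CC1(C)OC[C@@]2(O1)CC[C@@H](C(C)C)[C@@H]3C(O)C(=O)[C@H]23
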